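Target cannot appear faster than reagent at its full charge can strike the whole of the working catalyst, so that rate caps the flow of open intermediate into target.

all flasks: substrate 0.050 M; reagent 0.0650 M; free catalyst 2.5 mM; impurity 0.42 mM; time 4.0 min

| flask | temperature |
|---|---|
| eta | 110 °C |
| alpha | 85 °C |
| gamma | 135 °C |
| delta | 60 °C |

    free catalyst + open intermediate ⇌ catalyst intermediate (K1 = 58.7 /M, k1 = 82.7 /M/s, Ea1 = 45.0 kJ/mol, ΔH1 = −37.0 kJ/mol)
    reagent + catalyst intermediate → free catalyst + target (k2 = 0.952 /M/s, Ea2 = 68.0 kJ/mol)
    substrate + reagent → uncatalysed product (k3 = 0.00681 /M/s, Ea3 = 62.0 kJ/mol)
    substrate + free catalyst → free catalyst + open intermediate (k4 = 45.8 /M/s, Ea4 = 45.0 kJ/mol)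
    free catalyst + impurity → spent catalyst (k5 = 975 /M/s, Ea5 = 53.0 kJ/mol)
    (constants at 110 °C)

- the list of constants is for 110 °C, to be carried to other temperatures by the activation energies and enthalpies

- which flask leads in amount of open intermediate, in percent of the substrate charged ("all alike" within 1.5 percentage points) (eta / alpha / gamma / delta / all alike)
- how much open intermediate is there at the end, in percent of the substrate charged: eta
- how much open intermediate is there at the end, in percent of the substrate charged: alpha
- how much open intermediate is there at the end, in percent of the substrate charged: gamma
- how much open intermediate is there at the end, in percent of the substrate charged: delta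

- Reckon eta first, where the constants stand as listed.
- Remove the impurity. In eta it lasts about 0.410 s against free catalyst at its charge, far shorter than 4.0 min, so take the working catalyst W as charge less impurity: 2.08 mM.
- Define the drain ceiling D as the share of charged substrate that could become target in the given time, with reagent held at its charge and W held wholly as catalyst intermediate. For eta, D is 61.8%.
- Treat the binding step in eta as an equilibrium: catalyst intermediate falls back at 1.41 /s, faster than it goes forward at 0.0619 /s.
- Let θ be the share of W held as catalyst intermediate, the resting state of the round in eta. Open intermediate cannot exceed the substrate charge, so θ stays under 0.746, and target in eta stays under 46.1%.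
- Bound the opening. Free catalyst in eta stays above the unbound share of W at that limit of θ, so the life τ of substrate in eta is at most 41.3 s.
- Substrate left in eta is then under 0.300%, and uncatalysed product under 1.83%.
- Get the bound from below. Subtract these two, the target bound and the most that catalyst intermediate can hold, W, from the whole charge: open intermediate in eta is at least 47.6%.
- Join the ends for the estimated bound from above. In eta reagent keeps at least 0.631 of its charge. From τ onward, take θ at its equilibrium value for that floor of open intermediate, 0.583, and count the drain from τ onward.
- Target in eta then comes to at least about 18.8%, so open intermediate comes to at most about 78.7%.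
- Commit to the middle of the bracket for eta: 63.2%.
- The forecast gives 61% for eta, inside the bracket, with 73% for alpha, 30% for gamma and 42% for delta, and it names alpha the leader: “85 °C strikes the best balance with 110 °C second”.
- The flasks give 61.9% for eta, 73.4% for alpha, 30.3% for gamma and 42.7% for delta, so alpha leads, and eta lands inside the bracket. Eta holds 34.5% of target at 4.00 min, under its bound of 46.1%. Now take alpha's neighbour with 6.3 × 10⁻⁴ M of free catalyst. Its working catalyst is 0.210 mM, so its ceiling at alpha's temperature is 1.41%, and that flask holds 0.810% of target.

The numbers of this flask are those of an exercise, and the outcome is calculated.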